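**Retrosynthetic overview**
- Sacidumlignan A ⇒ 1-(3,5-dimethoxyphenyl)-5,7-dimethoxy-2,3-dimethylnaphthalene: both phenolic C–O bonds are made last, by twofold C–H hydroxylation at the only two C–H bonds that lie between two methoxy groups.
- That naphthalene ⇒ 1,1-bis(3,5-dimethoxyphenyl)prop-1-ene + propanal, by an oxidative benzannulation (C2–C3 bond first, then C4–C4a ring closure with loss of water).
- The alkene ⇒ ethyl propanoate + two equivalents of the Grignard reagent from 1-bromo-3,5-dimethoxybenzene.
- Ring order: both benzene rings are bought; the only ring formed is the dimethyl-bearing ring of the naphthalene (step 2). The two aryl groups are identical, so either one can become the benzo ring.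

Assumption: the target has no stereocentre and no stable chirality axis (the pendant aryl ring is symmetrical), so it is achiral and "single enantiomer" means the one structure drawn.

**Step 1**
Reactants: 1 1-bromo-3,5-dimethoxybenzene; 2 ethyl propanoate
Product: 5 1,1-bis(3,5-dimethoxyphenyl)prop-1-ene, via aryl Grignard reagent 3 (not isolated), via tertiary carbinol 4 (not isolated)
Conditions: 1 (2.3 equiv), Mg, THF, reflux; 2 (1.0 equiv), 0 °C to rt; 2 M HCl; then TsOH·H2O (5 mol %), toluene, 80 °C
Reagents that add atoms: magnesium, [Mg] (stays only in intermediate 3)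
Why: Double Grignard addition to the ester gives the symmetrical tertiary carbinol, and acid-catalysed E1 dehydration through the diaryl-stabilised cation gives the alkene, which has no E/Z isomers because both aryl groups are the same; no stereocentre is formed.

**Step 2**
Reactants: 5 1,1-bis(3,5-dimethoxyphenyl)prop-1-ene; 6 propanal
Product: 8 1-(3,5-dimethoxyphenyl)-5,7-dimethoxy-2,3-dimethylnaphthalene, via unsaturated aldehyde 7 (not isolated)
Conditions: 6 (3 equiv), (±)-5-benzyl-2-tert-butyl-3-methylimidazolidin-4-one·TFA (20 mol %), Cu(OTf)2 (2.5 equiv, added over 6 h), CF3CO2Na (2 equiv), TFA (3 equiv), i-PrCN/DME, rt; then TsOH·H2O (0.2 equiv), toluene, 80 °C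
Reagents that add atoms: none
Why: Proposed new method: an oxidative [4+2] benzannulation of a 1,1-diarylalkene with an enolisable aldehyde, in which the imidazolidinone enamine of 6 is oxidised by divalent copper to a 3π-electron radical cation (organo-SOMO activation) that adds to the methyl-bearing alkene carbon of 5 to give a diaryl-stabilised tertiary radical, a second divalent copper oxidises this radical (radical-polar crossover, oxidative elimination of the adjacent proton) to the β,γ-unsaturated aldehyde 7, and acid then drives a Bradsher-type cyclodehydration onto the ring position ortho and para to the two methoxy groups (either of the two equivalent aryl rings) to give aromatic 8 with erasure of the transient stereocentre of 7; the closest known reaction types are the organo-SOMO carbo-oxidation of styrenes and homo-ene α-alkylation of aldehydes with olefins, joined to the Bradsher cyclodehydration.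

**Step 3**
Reactants: 8 1-(3,5-dimethoxyphenyl)-5,7-dimethoxy-2,3-dimethylnaphthalene
Product: 11 sacidumlignan A, via dilithio compound 9 (not isolated), via bis(dimethyl boronate) 10 (not isolated)
Conditions: n-BuLi (3.0 equiv), THF, 0 °C to rt; B(OMe)3 (6 equiv), −78 °C to rt; AcOH, 30% aq. H2O2, 0 °C to rt
Reagents that add atoms: hydrogen peroxide, OO (supplies both phenolic oxygens); n-butyllithium, [Li]CCCC (lithium stays only in intermediate 9); trimethyl borate, COB(OC)OC (boron stays only in intermediate 10)
Why: Twofold directed ortho-metalation takes place at the two most acidic, doubly chelated C–H bonds (C6 of the naphthalene between the 5- and 7-methoxy groups, and C4 of the pendant ring between its two methoxy groups), and borylation followed by peroxide oxidation (1,2-aryl shift from boron to oxygen) turns each C–Li bond into the phenolic C–O bond; no stereocentre is involved.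

**Compound list**

| No. | Name | SMILES | Role |
|---|---|---|---|
| 1 | 1-bromo-3,5-dimethoxybenzene | COc1cc(Br)cc(OC)c1 | starting material |
| 2 | ethyl propanoate | CCC(=O)OCC | starting material |
| 3 | 3,5-dimethoxyphenylmagnesium bromide | COc1cc([Mg]Br)cc(OC)c1 | intermediate (not isolated) |
| 4 | 1,1-bis(3,5-dimethoxyphenyl)propan-1-ol | CCC(O)(c1cc(OC)cc(OC)c1)c1cc(OC)cc(OC)c1 | intermediate (not isolated) |
| 5 | 1,1-bis(3,5-dimethoxyphenyl)prop-1-ene | CC=C(c1cc(OC)cc(OC)c1)c1cc(OC)cc(OC)c1 | intermediate |
| 6 | propanal | CCC=O | starting material |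
| 7 | 4,4-bis(3,5-dimethoxyphenyl)-2,3-dimethylbut-3-enal (racemic) | O=CC(C)C(C)=C(c1cc(OC)cc(OC)c1)c1cc(OC)cc(OC)c1 | intermediate (not isolated) |
| 8 | 1-(3,5-dimethoxyphenyl)-5,7-dimethoxy-2,3-dimethylnaphthalene | COc1cc(OC)cc(-c2c(C)c(C)cc3c(OC)cc(OC)cc23)c1 | intermediate |
| 9 | 6-lithio-1-(4-lithio-3,5-dimethoxyphenyl)-5,7-dimethoxy-2,3-dimethylnaphthalene | COc1cc(-c2c(C)c(C)cc3c(OC)c([Li])c(OC)cc23)cc(OC)c1[Li] | intermediate (not isolated) |
| 10 | 6-(dimethoxyboryl)-1-[4-(dimethoxyboryl)-3,5-dimethoxyphenyl]-5,7-dimethoxy-2,3-dimethylnaphthalene | COc1cc(-c2c(C)c(C)cc3c(OC)c(B(OC)OC)c(OC)cc23)cc(OC)c1B(OC)OC | intermediate (not isolated) |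
| 11 | sacidumlignan A, 5-(4-hydroxy-3,5-dimethoxyphenyl)-1,3-dimethoxy-6,7-dimethylnaphthalen-2-ol (achiral) | COc1cc(-c2c(C)c(C)cc3c(OC)c(O)c(OC)cc23)cc(OC)c1O | target |

**Summary**
Total step count: 3. Longest linear sequence: 3 steps (1 → 5 → 8 → 11).

**Steps most likely to fail, with fallbacks**

Step 2 (the proposed new benzannulation) is the main risk. Radical addition to the trisubstituted alkene may be slow against self-coupling of the propanal enamine, and the electron-rich rings may be attacked by the radical or by the aldehyde. The fallback uses known chemistry and sets out from Grignard reagent 3 (made from 1 as in step 1). Addition of 3 (2.2 equiv) to 2,3-dimethylsuccinic anhydride (THF, −20 °C to rt, acidic work-up) gives 5,5-bis(3,5-dimethoxyphenyl)-3,4-dimethyloxolan-2-one F3 as a diastereomer mixture, which does not matter. Reduction with i-Bu2AlH (CH2Cl2, −78 °C) gives the lactol 5,5-bis(3,5-dimethoxyphenyl)-3,4-dimethyloxolan-2-ol F4. TsOH·H2O in toluene at 80 °C ionises and dehydrates the diaryl carbinol end to aldehyde 7, which undergoes Bradsher cyclodehydration. The fallback comes back to the route at 8, and the synthesis then has 4 steps.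

Step 3 is the second risk. Dilithiation may be incomplete or accompanied by benzylic metalation of the ring methyl groups, and 2,6-dimethoxyaryl boronates are prone to protodeboronation while the syringol-type products are sensitive to peroxide. The fallback sets out from 8 and makes the C–O bonds by Dakin-type oxidation of isolable aldehydes instead of boronate oxidation. Lithiation (n-BuLi, THF) and a DMF quench give 4-(6-formyl-5,7-dimethoxy-2,3-dimethylnaphthalen-1-yl)-2,6-dimethoxybenzaldehyde F5, which can be purified and checked for regiochemistry. Baeyer–Villiger oxidation with mCPBA (CH2Cl2, rt) gives the bis(formate) 4-[6-(formyloxy)-5,7-dimethoxy-2,3-dimethylnaphthalen-1-yl]-2,6-dimethoxyphenyl formate F6. Methanolysis (K2CO3, MeOH, rt) then comes back to the route at 11.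

Step 1 is the least risky. The possible problems are enolisation or incomplete second addition with the ester, and acid-promoted dimerisation of the electron-rich alkene during dehydration. The fallback avoids both the ester and the acid and sets out from 3. Addition of 3 to 3,5-dimethoxybenzaldehyde (THF, 0 °C) gives bis(3,5-dimethoxyphenyl)methanol F1. Oxidation with MnO2 (CH2Cl2, rt) gives 3,3',5,5'-tetramethoxybenzophenone F2. Wittig olefination with the ylide from EtPPh3Br and KOt-Bu (THF, reflux) comes back to the route at 5.

**Further compounds**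
F1 | step 1 | bis(3,5-dimethoxyphenyl)methanol | OC(c1cc(OC)cc(OC)c1)c1cc(OC)cc(OC)c1
F2 | step 1 | 3,3',5,5'-tetramethoxybenzophenone | O=C(c1cc(OC)cc(OC)c1)c1cc(OC)cc(OC)c1
F3 | step 2 | 5,5-bis(3,5-dimethoxyphenyl)-3,4-dimethyloxolan-2-one (diastereomer mixture) | O=C1OC(c2cc(OC)cc(OC)c2)(c2cc(OC)cc(OC)c2)C(C)C1C
F4 | step 2 | 5,5-bis(3,5-dimethoxyphenyl)-3,4-dimethyloxolan-2-ol (diastereomer mixture) | OC1OC(c2cc(OC)cc(OC)c2)(c2cc(OC)cc(OC)c2)C(C)C1C
F5 | step 3 | 4-(6-formyl-5,7-dimethoxy-2,3-dimethylnaphthalen-1-yl)-2,6-dimethoxybenzaldehyde | COc1cc(-c2c(C)c(C)cc3c(OC)c(C=O)c(OC)cc23)cc(OC)c1C=O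
F6 | step 3 | 4-[6-(formyloxy)-5,7-dimethoxy-2,3-dimethylnaphthalen-1-yl]-2,6-dimethoxyphenyl formate | COc1cc(-c2c(C)c(C)cc3c(OC)c(OC=O)c(OC)cc23)cc(OC)c1OC=O
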